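## Retrosynthetic overview
1. 5 ⇒ 3: cut the ring B C2'–OH bond, which lies para to the 5'-OH. It is made last, by para C–H oxygenation of the ring B phenolate (key C–O bond, new step).
2. 3 ⇒ 2: cut the C6–OMe and C8–OMe bonds. Both are made in one operation by copper-mediated C–O coupling of a 6,8-dibromide with methoxide.
3. 2 ⇒ 1: ring A-selective dibromination of diosmetin. The bromines first block ring A and then serve as the coupling handles.
4. Ring order: no ring is built. Rings A, C and B arrive intact in 1, the work goes into three aryl C–O bonds, and no protecting group is used.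

Assumption: the SMILES contains no stereocentre and no stereogenic double bond, so 5 is achiral and no enantiomer question arises. Diosmetin 1, the aglycone of the bulk drug diosmin, is taken as a purchasable multi-gram starting material.

## Route

Step 1
Reactants: 1 diosmetin (5,7,3'-trihydroxy-4'-methoxyflavone)
Product: 2 6,8-dibromodiosmetin (6,8-dibromo-5,7,3'-trihydroxy-4'-methoxyflavone)
Conditions: NBS (2.05 equiv), DMF, −10 to 0 °C, dark, 2 h; H2O, filter
Reagents that add atoms: N-bromosuccinimide, O=C1CCC(=O)N1Br
Why: Electrophilic aromatic bromination (SEAr): C6 and C8 of the phloroglucinol-type ring A each sit ortho or para to three oxygen donors and react far faster than ring B, which has one free phenol and is tied to the electron-poor C2 of the pyranone, so two equivalents stop at the 6,8-dibromide.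

Step 2
Reactants: 2 6,8-dibromodiosmetin
Product: 3 acerosin (5,7,3'-trihydroxy-6,8,4'-trimethoxyflavone)
Conditions: NaOMe (25% in MeOH, 12 equiv), CuBr (0.4 equiv), DMF, Ar, 110 °C, 6 h; then cold 2 M HCl, filter
Reagents that add atoms: sodium methoxide, [Na+].[O-]C
Why: Ullmann-type C–O coupling (copper-promoted methanolysis of aryl bromides): a monovalent copper methoxide adds to each C–Br bond and reductive elimination from trivalent copper gives the two aryl methyl ethers, while the free phenols sit as inert phenolates, ring B carries no halide, and any base-induced opening and reclosure of ring C (Wessely–Moser) is degenerate because the opened ring A is symmetric.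

Step 3
Reactants: 3 acerosin
Product: 5 5,7,2',5'-tetrahydroxy-6,8,4'-trimethoxyflavone (target), via potassium aryl sulfate 4 (not isolated)
Conditions: K2S2O8 (0.95 equiv, added over 3 h), aq KOH (pH-stat 10.5), pyridine co-solvent, Ar, 5 to 20 °C, 24 h; HCl to pH 4, EtOAc wash (recovers 3); then 2 M HCl, Ar, 85 °C, 1 h
Reagents that add atoms: potassium peroxydisulfate, [K+].[K+].[O-]S(=O)(=O)OOS(=O)(=O)[O-]
Why: Proposed new method: an Elbs-type peroxydisulfate para C–H oxygenation steered onto ring B of an unprotected flavone, not yet shown for a substrate whose ring A carries two free phenols but no C–H; at pH 10.5 compound 3 is the 7,3'-dianion (the 5-OH stays locked in its hydrogen bond to C4=O) and the 7-phenolate is a delocalised vinylogous carboxylate whose ortho and para carbons are all substituted, so the only carbon nucleophile able to rearomatise is C6', para to the 3'-phenolate, which attacks the O–O bond of S2O8(2−) in an SN2-at-oxygen step, expels sulfate and tautomerises to aryl sulfate 4, whose anionic, electron-poor sulfate group stops over-oxidation and holds 4 in water while unreacted 3 is extracted, ortho attack at C2' being disfavoured by charge repulsion and by the flanking ring C, and acid hydrolysis by S–O cleavage then frees the new phenol (old C6' becomes C2', old 3'-OH becomes 5'-OH); closest known reaction type: Elbs persulfate oxidation of simple phenols, as in 3-hydroxybenzoic acid to gentisic acid.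

## Compound list
1 | diosmetin, 5,7-dihydroxy-2-(3-hydroxy-4-methoxyphenyl)-4H-chromen-4-one | COc1ccc(cc1O)-c2cc(=O)c3c(O)cc(O)cc3o2 | starting material
2 | 6,8-dibromodiosmetin, 6,8-dibromo-5,7-dihydroxy-2-(3-hydroxy-4-methoxyphenyl)-4H-chromen-4-one | COc1ccc(cc1O)-c2cc(=O)c3c(O)c(Br)c(O)c(Br)c3o2 | intermediate
3 | acerosin, 5,7-dihydroxy-2-(3-hydroxy-4-methoxyphenyl)-6,8-dimethoxy-4H-chromen-4-one | COc1ccc(cc1O)-c2cc(=O)c3c(O)c(OC)c(O)c(OC)c3o2 | intermediate
4 | potassium 2-(5,7-dihydroxy-6,8-dimethoxy-4-oxo-4H-chromen-2-yl)-4-hydroxy-5-methoxyphenyl sulfate | COc1cc(OS(=O)(=O)[O-])c(cc1O)-c2cc(=O)c3c(O)c(OC)c(O)c(OC)c3o2.[K+] | intermediate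
5 | 5,7-dihydroxy-2-(2,5-dihydroxy-4-methoxyphenyl)-6,8-dimethoxy-4H-chromen-4-one (achiral) | COc1cc(O)c(-c2cc(=O)c3c(O)c(OC)c(O)c(OC)c3o2)cc1O | target

## Step count and risks
Total step count: 3. Longest linear sequence: 3 steps (1 → 2 → 3 → 5). Estimated yields are roughly 85%, 60% and 30–40%; the last figure is higher when counted on recovered 3.

**Step 3 (the proposed new step).**
- Risk: conversion may be low. One-electron oxidation of the electron-rich ring A could give a 5,8-quinone with loss of methanol, or dark polymeric material.
- Fallback (known chemistry): it sets out from 3 and changes from polar C–H sulfonyloxylation to a radical phenol-to-quinone oxidation followed by reduction.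
- A Teuber oxidation uses (KSO3)2NO (2.2 equiv) in KH2PO4-buffered water/acetone at 0 to 20 °C. It attacks the only phenol with a free para position and gives the ring B para-quinone 2-(5,7-dihydroxy-6,8-dimethoxy-4-oxo-4H-chromen-2-yl)-5-methoxy-1,4-benzoquinone F1.
- Shaking F1 with Na2S2O4 in EtOAc/water reduces it to the hydroquinone. The fallback comes back to the route at 5.

**Step 2.**
- Risk: hydrodebromination or incomplete exchange on the polyanion would give mixtures of mono-methoxy products.
- Fallback: it sets out from 2 and changes both the substrate state (neutral and protected instead of a polyanion) and the metal.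
- BnBr/K2CO3 in DMF at 70 °C gives 5,7,3'-tris(benzyloxy)-6,8-dibromo-4'-methoxyflavone F2.
- A Buchwald-type etherification at zerovalent palladium (Pd2(dba)3, tBuBrettPhos, MeOH, Cs2CO3, toluene, 80 °C) gives 5,7,3'-tris(benzyloxy)-6,8,4'-trimethoxyflavone F3.
- Hydrogenolysis (H2, Pd/C, EtOAc–MeOH, rt) removes the three benzyl groups. The fallback comes back to the route at 3.

**Step 1.**
- Risk: competing bromination of ring B or of C3 under neutral SEAr conditions. Isovanillin-type rings are known to be halogenated next to the phenol.
- Fallback: it sets out from 1 and replaces kinetic SEAr on neutral phenols by a pKa-gated halogenation.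
- With I2 (2.1 equiv) and NaHCO3 in aqueous THF at 0 °C, only the acidic 7-OH is ionised. Ring A then reacts as a vinylogous enolate while the ring B phenol stays neutral, giving 6,8-diiododiosmetin F4.
- F4 is carried through the CuBr/NaOMe coupling at 90 °C. The fallback comes back to the route at 3 and bypasses 2.

## Further compounds
F1 | step 3 | 2-(5,7-dihydroxy-6,8-dimethoxy-4-oxo-4H-chromen-2-yl)-5-methoxycyclohexa-2,5-diene-1,4-dione | COC1=CC(=O)C(=CC1=O)c2cc(=O)c3c(O)c(OC)c(O)c(OC)c3o2
F2 | step 2 | 5,7-bis(benzyloxy)-2-[3-(benzyloxy)-4-methoxyphenyl]-6,8-dibromo-4H-chromen-4-one | COc1ccc(cc1OCc4ccccc4)-c2cc(=O)c3c(OCc5ccccc5)c(Br)c(OCc6ccccc6)c(Br)c3o2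
F3 | step 2 | 5,7-bis(benzyloxy)-2-[3-(benzyloxy)-4-methoxyphenyl]-6,8-dimethoxy-4H-chromen-4-one | COc1ccc(cc1OCc4ccccc4)-c2cc(=O)c3c(OCc5ccccc5)c(OC)c(OCc6ccccc6)c(OC)c3o2
F4 | step 1 | 5,7-dihydroxy-2-(3-hydroxy-4-methoxyphenyl)-6,8-diiodo-4H-chromen-4-one | COc1ccc(cc1O)-c2cc(=O)c3c(O)c(I)c(O)c(I)c3o2
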